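**Retrosynthetic overview**
- Building blocks: (+)-catechin 1, used as its ring B diphenylmethylene ketal 2, and two molecules of (2R,3S)-mesquitol 3. Together they carry all six stereocentres.
- Key disconnections: the two biaryl bonds, mesquitol C5–catechin C8 and mesquitol C5–catechin C6. Each is traced back to conjugate addition of ring A of 2 to the anodically generated ring A o-quinone 4 of 3, through the mono-arylated ketals 5 and 6 to the trimer ketal 7.
- Last disconnection: the ketal C–O bonds of 7, cleaved by hydrogenolysis to the target 8.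
- Ring formation: no ring of the target is built. All nine rings arrive intact in 1 and 3; the only ring made, and later removed, is the temporary dioxole of 2.

Assumption: the SMILES fixes six stereocentres but no axial configuration, so the two biaryl axes are left uncontrolled (rotamer mixture accepted), and (2R,3S)-mesquitol is taken as a purchasable, inexpensive Prosopis heartwood isolate, like (+)-catechin.

**Step 1**
Reactants: 1 (+)-catechin
Product: 2 3',4'-O-diphenylmethylene-(+)-catechin
Conditions: Ph2CCl2 (1.5 equiv), Ph2O, 175 °C, 20 min, N2 sweep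
Reagents that add atoms: dichlorodiphenylmethane, ClC(Cl)(c1ccccc1)c1ccccc1
Why: Thermal ketalisation by a gem-dichloride (the standard diphenylmethylene catechol protection) can close a five-membered 1,3-benzodioxole only on the ring B 1,2-diol, the meta-placed ring A phenols and the 3-OH giving at most reversible chloro-ethers, and the base-free conditions leave the purchased C2 and C3 centres (2R,3S) untouched.

**Step 2**
Reactants: 2 3',4'-O-diphenylmethylene-(+)-catechin (1.0 equiv); 3 (2R,3S)-mesquitol (2.6 equiv)
Product: 7 6,8-bis[(2R,3S)-mesquitol-5-yl]-3',4'-O-diphenylmethylene-(+)-catechin, via mesquitol ring A o-quinone 4 (not isolated), via C8-monoarylated ketal 5 (not isolated), via C6-monoarylated ketal 6 (not isolated)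
Conditions: carbon-felt anode, Pt cathode, divided cell (Nafion), +0.30 V vs Ag/AgCl (about 50 mV past the first anodic peak of 3 by CV), 4.2 F per mol of 2, NaOAc/AcOH buffer (0.2 M, pH 5)–MeCN 1:1, 5 °C, Ar; then −0.15 V, 15 min; Sephadex LH-20
Reagents that add atoms: none
Why: Proposed new method: a potential-gated, twofold anodic cross-dehydrogenative arylation between two unprotected flavan-3-ol rings; the anode removes two electrons and two protons from the ring A 3-alkoxycatechol of 3, its most easily oxidised site (any ring B quinone is returned by fast catechol–quinone redox exchange), giving o-quinone 4, whose C5 (β-carbon of the C7 enone, para to the C8 oxygen) takes up the phloroglucinol-type carbons of 2 in a conjugate addition, mainly C8 first (5) and partly C6 first (6), followed by rearomatising tautomerisation and a second round at the remaining carbon, both mono-adducts converging on 7; the 5-arylated catechols are blocked at C5 and are kept reduced by the excess of 3 and by the final cathodic polish, pH 5 and 5 °C hold back quinone-methide tautomerisation and epimerisation so that no stereocentre is made or touched (axes uncontrolled); the closest known reaction type is the anodic oxidation of simple catechols, including 3-methoxycatechol which is attacked at the corresponding carbon, in the presence of C-nucleophiles (electrochemical Michael arylation, EC mechanism), not yet shown for flavan-3-ol partners or as a double coupling.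

**Step 3**
Reactants: 7 6,8-bis[(2R,3S)-mesquitol-5-yl]-3',4'-O-diphenylmethylene-(+)-catechin
Product: 8 (2R,3S)-mesquitol-(5→6)-(+)-catechin-(8→5)-(2R,3S)-mesquitol (target)
Conditions: H2 (1 atm), Pd(OH)2/C (20 wt%), THF–MeOH 1:1, rt, 3 h; filter under Ar, Sephadex LH-20
Reagents that add atoms: none
Why: Hydrogenolysis of the doubly benzylic ketal C–O bonds (standard diphenylmethylene removal) frees the ring B catechol as diphenylmethane leaves, while the singly benzylic C2–O1 bonds of the three flavan units survive 1 atm H2 at room temperature, so all six purchased stereocentres reach the target unchanged.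

**Compound list**
1 | (+)-catechin, (2R,3S)-2-(3,4-dihydroxyphenyl)chromane-3,5,7-triol | Oc1cc(O)c2c(c1)O[C@H](c1ccc(O)c(O)c1)[C@@H](O)C2 | starting material
2 | 3',4'-O-diphenylmethylene-(+)-catechin, (2R,3S)-2-(2,2-diphenyl-1,3-benzodioxol-5-yl)chromane-3,5,7-triol | Oc1cc(O)c2c(c1)O[C@H](c1ccc3OC(c4ccccc4)(c4ccccc4)Oc3c1)[C@@H](O)C2 | intermediate
3 | (2R,3S)-mesquitol, (2R,3S)-2-(3,4-dihydroxyphenyl)chromane-3,7,8-triol | Oc1ccc([C@H]2Oc3c(O)c(O)ccc3C[C@@H]2O)cc1O | starting material
4 | mesquitol ring A o-quinone, (2R,3S)-2-(3,4-dihydroxyphenyl)-3-hydroxy-3,4-dihydro-2H-chromene-7,8-dione | O=C1C=CC2=C(C1=O)O[C@H](c1ccc(O)c(O)c1)[C@@H](O)C2 | intermediate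
5 | C8-monoarylated ketal, 8-[(2R,3S)-mesquitol-5-yl]-3',4'-O-diphenylmethylene-(+)-catechin | Oc1cc(O)c2c(c1-c1cc(O)c(O)c3c1C[C@H](O)[C@@H](c1ccc(O)c(O)c1)O3)O[C@H](c1ccc3OC(c4ccccc4)(c4ccccc4)Oc3c1)[C@@H](O)C2 | intermediate
6 | C6-monoarylated ketal, 6-[(2R,3S)-mesquitol-5-yl]-3',4'-O-diphenylmethylene-(+)-catechin | Oc1cc2c(c(O)c1-c1cc(O)c(O)c3c1C[C@H](O)[C@@H](c1ccc(O)c(O)c1)O3)C[C@H](O)[C@@H](c1ccc3OC(c4ccccc4)(c4ccccc4)Oc3c1)O2 | intermediate
7 | 6,8-bis[(2R,3S)-mesquitol-5-yl]-3',4'-O-diphenylmethylene-(+)-catechin | Oc1ccc([C@H]2Oc3c(O)c(O)cc(-c4c(O)c5c(c(-c6cc(O)c(O)c7c6C[C@H](O)[C@@H](c6ccc(O)c(O)c6)O7)c4O)O[C@H](c4ccc6OC(c8ccccc8)(c8ccccc8)Oc6c4)[C@@H](O)C5)c3C[C@@H]2O)cc1O | intermediate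
8 | (2R,3S)-mesquitol-(5→6)-(+)-catechin-(8→5)-(2R,3S)-mesquitol, all six centres 2R,3S in each flavan unit | Oc1ccc([C@H]2Oc3c(O)c(O)cc(-c4c(O)c5c(c(-c6cc(O)c(O)c7c6C[C@H](O)[C@@H](c6ccc(O)c(O)c6)O7)c4O)O[C@H](c4ccc(O)c(O)c4)[C@@H](O)C5)c3C[C@@H]2O)cc1O | target

**Total step count:** 3
**Longest linear sequence:** 3 steps (1 → 2 → 7 → 8); mesquitol 3 enters unchanged at step 2.

**Three steps most likely to fail**

Step 2 (the proposed new step). The risks are further oxidation of the arylated catechols (intramolecular phenol addition to a product quinone), oxidation of ring B of 3, tautomerisation of 4 to a quinone methide at C4, self-coupling of 3, and stalling at 5 and 6. The fallback uses known chemistry, sets out from 3 (together with 2) and comes back at 7. It replaces the electrode by a two-stage, reagent-based biomimetic oxidative coupling. Mesquitol 3 is oxidised ex situ with Ag2O (1.0 equiv, Na2SO4, dry acetone–THF, −15 °C). The silver residue is filtered off cold under argon, and the solution of preformed quinone 4 is run into 2 in MeCN/acetate buffer; addition of phloroglucinol-type rings to preformed o-quinones is established. The cycle is repeated until 5 and 6 are consumed. Because reagent oxidation is less selective, the crude product is peracetylated (Ac2O, pyridine, DMAP) to the trimer ketal tridecaacetate F3. F3 is purified on silica gel and deacetylated (K2CO3, MeOH–THF, 0 °C, Ar, AcOH quench) to give 7.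

Step 1. The risks are a moderate yield, tar formation in the hot melt, and C-benzhydrylation of ring A at C6 or C8. The fallback sets out from 1 and comes back at 8. It drops the protecting group: 1 is electrolysed directly with 3 under the step 2 conditions, with the potential held at the foot of the first wave of 3 so that ring B of catechin is guarded by potential control alone. The reaction runs through 4 and the free dimers mesquitol-(5→8)-catechin F1 and mesquitol-(5→6)-catechin F2 straight to 8 (Sephadex LH-20), skipping 7 and step 3. The price is more self-condensation of catechin.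

Step 3. The risks are adsorption of the polyphenol on the catalyst, slow hydrogenolysis of C2–O1, and air oxidation on work-up. The fallback sets out from 7 and comes back at 8. It cleaves the ketal hydrolytically instead of reductively (AcOH–H2O 4:1, 100 °C, Ar), giving benzophenone. The trimer has only biaryl links and no acid-labile C4 interflavan bond, so it tolerates hot aqueous acid. New compounds on this path: none F0.

**Further compounds**
F1 | step 1 | mesquitol-(5→8)-catechin, 8-[(2R,3S)-mesquitol-5-yl]-(+)-catechin, free phenol | Oc1cc(O)c2c(c1-c1cc(O)c(O)c3c1C[C@H](O)[C@@H](c1ccc(O)c(O)c1)O3)O[C@H](c1ccc(O)c(O)c1)[C@@H](O)C2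
F2 | step 1 | mesquitol-(5→6)-catechin, 6-[(2R,3S)-mesquitol-5-yl]-(+)-catechin, free phenol | Oc1cc2c(c(O)c1-c1cc(O)c(O)c3c1C[C@H](O)[C@@H](c1ccc(O)c(O)c1)O3)C[C@H](O)[C@@H](c1ccc(O)c(O)c1)O2
F3 | step 2 | trimer ketal tridecaacetate, all thirteen hydroxyls of 7 acetylated | CC(=O)Oc1ccc([C@H]2Oc3c(OC(C)=O)c(OC(C)=O)cc(-c4c(OC(C)=O)c5c(c(-c6cc(OC(C)=O)c(OC(C)=O)c7c6C[C@H](OC(C)=O)[C@@H](c6ccc(OC(C)=O)c(OC(C)=O)c6)O7)c4OC(C)=O)O[C@H](c4ccc6OC(c8ccccc8)(c8ccccc8)Oc6c4)[C@@H](OC(C)=O)C5)c3C[C@@H]2OC(C)=O)cc1OC(C)=O
F0 | step 3 | none | none
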